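**Strategy.** Everything rests on a convergent [3+3] closure of the pyran ring between a menthone-derived spiro allylic alcohol and a fluoroarene that already carries both formyl groups and an ortho alkyne. In one pot the alkoxide displaces fluoride at the aromatic carbon ortho and para to the two CHO groups (aryl C–O bond). An iron hydride then turns the adjacent cyclopentene into the tertiary radical at the methyl-bearing carbon, which closes 6-exo-dig onto the alkyne (benzylic C–quaternary C bond) and is reduced further to the isobutyl chain. The step exploits the cis-fused pyran/cyclopentane junction: the carbinol stereocentre relays through the oxygen tether to the quaternary and benzylic carbons.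

Key step: step 10

Assumption: the isopropyl-bearing carbon alpha to the ring ketone in 1–7 may epimerise under base; this is of no consequence because that carbon becomes sp2 in step 5, and the SMILES show the menthone configuration.

**Step 1**
Reactants: 1 (−)-menthone, (2S,5R)-5-methyl-2-(propan-2-yl)cyclohexan-1-one
Product: 2 (3R,6S)-2-(hydroxymethylidene)-3-methyl-6-(propan-2-yl)cyclohexan-1-one
Conditions: HCO2Et, NaH, cat. EtOH, THF, 0 → 25 °C; then aq. HCl
Reagents that add atoms: ethyl formate, CCOC=O
Why: Claisen-type formylation can only be driven at the CH2 alpha-carbon, where the beta-keto aldehyde is drained as its enolate; the methyl-bearing stereocentre is not touched.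

**Step 2**
Reactants: 2 (3R,6S)-2-(hydroxymethylidene)-3-methyl-6-(propan-2-yl)cyclohexan-1-one
Product: 4 (1S,2R,5S)-2-methyl-6-oxo-5-(propan-2-yl)-1-(prop-2-en-1-yl)cyclohexane-1-carbaldehyde, via allyl enol ether 3 (not isolated)
Conditions: allyl bromide, K2CO3, acetone, 56 °C; then solvent change to xylene, 140 °C
Reagents that add atoms: allyl bromide, C=CCBr
Why: O-allylation followed by Claisen rearrangement should deliver the allyl group anti to the neighbouring methyl group, which sits pseudo-axial to avoid allylic strain with the exocyclic enol ether, so allyl ends trans and CHO cis to that methyl.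

**Step 3**
Reactants: 4 (1S,2R,5S)-2-methyl-6-oxo-5-(propan-2-yl)-1-(prop-2-en-1-yl)cyclohexane-1-carbaldehyde
Product: 6 (2S,3R,6S)-3-methyl-2-{(1S)-2-methyl-1-[(triethylsilyl)oxy]prop-2-en-1-yl}-6-(propan-2-yl)-2-(prop-2-en-1-yl)cyclohexan-1-one, via bromomagnesium alkoxide 5 (not isolated)
Conditions: CH2=C(CH3)MgBr, THF, −78 °C; then Et3SiOTf, 2,6-lutidine, −78 → 0 °C
Reagents that add atoms: isopropenylmagnesium bromide, CC(=C)[Mg]Br; triethylsilyl trifluoromethanesulfonate, CC[Si](CC)(CC)OS(=O)(=O)C(F)(F)F
Why: Cram-chelate Grignard addition, in which magnesium bridges the aldehyde and ketone oxygens and the reagent attacks from the allyl face, away from the methyl-bearing ring carbon, should set the (S)-carbinol, which is silylated in the same flask.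

**Step 4**
Reactants: 6 (2S,3R,6S)-3-methyl-2-{(1S)-2-methyl-1-[(triethylsilyl)oxy]prop-2-en-1-yl}-6-(propan-2-yl)-2-(prop-2-en-1-yl)cyclohexan-1-one
Product: 7 (1S,5S,7S,10R)-2,10-dimethyl-7-(propan-2-yl)-1-[(triethylsilyl)oxy]spiro[4.5]dec-2-en-6-one
Conditions: second-generation Grubbs catalyst RuCl2(=CHPh)(H2IMes)(PCy3) (5 mol%), CH2Cl2, 40 °C
Reagents that add atoms: none
Why: Ring-closing metathesis of the allyl and isopropenyl groups should close the trisubstituted cyclopentene with loss of ethene; no stereocentre is affected.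

**Step 5**
Reactants: 7 (1S,5S,7S,10R)-2,10-dimethyl-7-(propan-2-yl)-1-[(triethylsilyl)oxy]spiro[4.5]dec-2-en-6-one
Product: 8 (1S,5S,10R)-2,10-dimethyl-7-(propan-2-yl)-1-[(triethylsilyl)oxy]spiro[4.5]deca-2,6-dien-6-yl trifluoromethanesulfonate
Conditions: KN(SiMe3)2, THF, −78 → 0 °C; then PhNTf2, 0 °C
Reagents that add atoms: N-phenylbis(trifluoromethanesulfonimide), O=S(=O)(N(c1ccccc1)S(=O)(=O)C(F)(F)F)C(F)(F)F
Why: The ketone can enolise only toward the isopropyl-bearing carbon because the other alpha-carbon is the spiro centre, so O-triflation of the enolate should give a single enol triflate.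

**Step 6**
Reactants: 8 (1S,5S,10R)-2,10-dimethyl-7-(propan-2-yl)-1-[(triethylsilyl)oxy]spiro[4.5]deca-2,6-dien-6-yl trifluoromethanesulfonate
Product: 10 (1S,5R,10R)-2,10-dimethyl-7-(propan-2-yl)spiro[4.5]deca-2,6-dien-1-ol, via silyl ether 9 (not isolated)
Conditions: Pd(OAc)2, PPh3, HCO2H, Bu3N, DMF, 60 °C; then Bu4NF, THF, 25 °C
Reagents that add atoms: none
Why: Palladium-catalysed formate reduction of the enol triflate (oxidative addition, formate exchange, decarboxylation, C–H reductive elimination) should give the trisubstituted cyclohexene, and fluoride then removes the silyl group.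

**Step 7**
Reactants: 11 4-fluoro-2,6-dimethoxybenzaldehyde
Product: 12 4-fluoro-2,6-dimethoxybenzene-1,3-dicarbaldehyde
Conditions: Cl2CHOCH3, TiCl4, CH2Cl2, 0 → 25 °C; then H2O
Reagents that add atoms: dichloromethyl methyl ether, COC(Cl)Cl; water, O
Why: Rieche formylation; the two free ring positions are equivalent and each is ortho to one OMe and para to the other, so one dialdehyde should form.

**Step 8**
Reactants: 12 4-fluoro-2,6-dimethoxybenzene-1,3-dicarbaldehyde
Product: 13 5-bromo-4-fluoro-2,6-dimethoxybenzene-1,3-dicarbaldehyde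
Conditions: N-bromosuccinimide, CF3CO2H, MeCN, 25 → 50 °C
Reagents that add atoms: N-bromosuccinimide, O=C1CCC(=O)N1Br
Why: Electrophilic aromatic bromination at the only remaining ring position, which is activated by an ortho and a para methoxy group.

**Step 9**
Reactants: 13 5-bromo-4-fluoro-2,6-dimethoxybenzene-1,3-dicarbaldehyde
Product: 14 4-fluoro-2,6-dimethoxy-5-(3-methylbut-1-yn-1-yl)benzene-1,3-dicarbaldehyde
Conditions: 3-methylbut-1-yne, Pd(PPh3)2Cl2, CuI, Et3N, DMF, 60 °C (sealed tube)
Reagents that add atoms: 3-methylbut-1-yne, CC(C)C#C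
Why: Sonogashira coupling of the electron-poor aryl bromide; a tertiary amine is used so that the activated fluoride is not displaced.

**Step 10**
Reactants: 10 (1S,5R,10R)-2,10-dimethyl-7-(propan-2-yl)spiro[4.5]deca-2,6-dien-1-ol and 14 4-fluoro-2,6-dimethoxy-5-(3-methylbut-1-yn-1-yl)benzene-1,3-dicarbaldehyde
Product: 17 di-O-methyl ether of the target, via aryl ether 15 (not isolated), via alkylidene chroman 16 (not isolated)
Conditions: NaH, THF/DMF, 0 → 25 °C; then AcOH (0.1 equiv), Fe(acac)3 (30 mol%), PhSiH3, EtOH, 60 °C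
Reagents that add atoms: none
Why: Proposed new method: the sodium alkoxide of 10 displaces fluoride from 14 by addition–elimination at the ring carbon ortho and para to the two formyl groups (aryl C–O bond, carbinol configuration untouched) to give 15, and the iron hydride generated from Fe(acac)3 and PhSiH3 then transfers a hydrogen atom to the CH terminus of the cyclopentene, which leaves a tertiary radical on the methyl-bearing carbon next to the ether carbon. This radical closes the pyran ring by 6-exo-dig attack on the proximal alkyne carbon (bond from the future benzylic carbon to the quaternary carbon); the vinyl radical is quenched to 16, whose styrene-type double bond takes up hydrogen by a second hydrogen-atom transfer and reduction of the resulting benzylic radical. The closest known reactions are SNAr etherification of formyl-activated fluoroarenes, iron-hydride (Mukaiyama-type hydrogen-atom transfer) reductive radical cyclisation of unactivated alkenes onto pi-acceptors, and hydrogen-atom-transfer hydrogenation of styrenes; their merger in one flask with an aryl alkyne as acceptor for a quaternary centre has no precedent. The quaternary centre is controlled by the carbinol stereocentre through the three-atom O–aryl tether, which permits only the cis-fused six/five junction. The benzylic centre is controlled in the last hydrogen transfer, which should reach the planar benzylic radical from the convex face, anti to the cyclopentane and the spiro ring, so that the isobutyl group ends cis to the ring CH2 on the quaternary carbon. The step needs hydrogen-atom transfer to the cyclopentene in preference to the cyclohexene, the alkyne and the formyl groups, which should be secured by shielding of the cyclohexene CH by the spiro carbon and the isopropyl group, the low reactivity of alkynes and aryl aldehydes toward metal-hydride hydrogen-atom transfer, and a limited charge of silane.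

**Step 11**
Reactants: 17 di-O-methyl ether of the target
Product: 18 CNP0121396.3 (target)
Conditions: BCl3, CH2Cl2, −78 → 0 °C; then H2O
Reagents that add atoms: none
Why: Boron trichloride chelates each formyl oxygen and should cleave the two ortho methyl ethers by chloride attack at methyl, while the pyran oxygen on a neopentyl secondary carbon and the trisubstituted alkene should survive at low temperature; no stereocentre is touched.

**Compound list**

1 | (−)-menthone, (2S,5R)-5-methyl-2-(propan-2-yl)cyclohexan-1-one | C[C@@H]1CC[C@@H](C(C)C)C(=O)C1 | starting material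
2 | (3R,6S)-2-(hydroxymethylidene)-3-methyl-6-(propan-2-yl)cyclohexan-1-one | C[C@@H]1CC[C@@H](C(C)C)C(=O)C1=CO | intermediate
3 | (3R,6S)-3-methyl-6-(propan-2-yl)-2-[(prop-2-en-1-yloxy)methylidene]cyclohexan-1-one | C[C@@H]1CC[C@@H](C(C)C)C(=O)C1=COCC=C | intermediate
4 | (1S,2R,5S)-2-methyl-6-oxo-5-(propan-2-yl)-1-(prop-2-en-1-yl)cyclohexane-1-carbaldehyde | C=CC[C@@]1(C=O)[C@H](C)CC[C@@H](C(C)C)C1=O | intermediate
5 | bromomagnesium alkoxide of the (1S)-carbinol formed from 4 | C=CC[C@@]1([C@@H](O[Mg]Br)C(C)=C)[C@H](C)CC[C@@H](C(C)C)C1=O | intermediate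
6 | (2S,3R,6S)-3-methyl-2-{(1S)-2-methyl-1-[(triethylsilyl)oxy]prop-2-en-1-yl}-6-(propan-2-yl)-2-(prop-2-en-1-yl)cyclohexan-1-one | C=CC[C@@]1([C@@H](O[Si](CC)(CC)CC)C(C)=C)[C@H](C)CC[C@@H](C(C)C)C1=O | intermediate
7 | (1S,5S,7S,10R)-2,10-dimethyl-7-(propan-2-yl)-1-[(triethylsilyl)oxy]spiro[4.5]dec-2-en-6-one | CC[Si](CC)(CC)O[C@H]2C(C)=CC[C@@]21C(=O)[C@H](C(C)C)CC[C@H]1C | intermediate
8 | (1S,5S,10R)-2,10-dimethyl-7-(propan-2-yl)-1-[(triethylsilyl)oxy]spiro[4.5]deca-2,6-dien-6-yl trifluoromethanesulfonate | CC[Si](CC)(CC)O[C@H]2C(C)=CC[C@@]21C(OS(=O)(=O)C(F)(F)F)=C(C(C)C)CC[C@H]1C | intermediate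
9 | triethyl{[(1S,5R,10R)-2,10-dimethyl-7-(propan-2-yl)spiro[4.5]deca-2,6-dien-1-yl]oxy}silane | CC[Si](CC)(CC)O[C@H]2C(C)=CC[C@@]21C=C(C(C)C)CC[C@H]1C | intermediate
10 | (1S,5R,10R)-2,10-dimethyl-7-(propan-2-yl)spiro[4.5]deca-2,6-dien-1-ol | O[C@H]2C(C)=CC[C@@]21C=C(C(C)C)CC[C@H]1C | intermediate
11 | 4-fluoro-2,6-dimethoxybenzaldehyde | COc1cc(F)cc(OC)c1C=O | starting material
12 | 4-fluoro-2,6-dimethoxybenzene-1,3-dicarbaldehyde | COc1cc(F)c(C=O)c(OC)c1C=O | intermediate
13 | 5-bromo-4-fluoro-2,6-dimethoxybenzene-1,3-dicarbaldehyde | COc1c(Br)c(F)c(C=O)c(OC)c1C=O | intermediate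
14 | 4-fluoro-2,6-dimethoxy-5-(3-methylbut-1-yn-1-yl)benzene-1,3-dicarbaldehyde | COc1c(C#CC(C)C)c(F)c(C=O)c(OC)c1C=O | intermediate
15 | 4-{[(1S,5R,10R)-2,10-dimethyl-7-(propan-2-yl)spiro[4.5]deca-2,6-dien-1-yl]oxy}-2,6-dimethoxy-5-(3-methylbut-1-yn-1-yl)benzene-1,3-dicarbaldehyde | CC(C)C#Cc1c(OC)c(C=O)c(OC)c(C=O)c1O[C@H]2C(C)=CC[C@@]21C=C(C(C)C)CC[C@H]1C | intermediate
16 | cis-fused cyclopenta[b]chromene of 17 with an exocyclic C=CH–CH(CH3)2 double bond at the benzylic carbon (E/Z mixture), other centres as in 17 | CC(C)C=C1c2c(OC)c(C=O)c(OC)c(C=O)c2O[C@H]2[C@]1(C)CC[C@@]21C=C(C(C)C)CC[C@H]1C | intermediate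
17 | di-O-methyl ether of the target (OCH3 in place of both OH; benzylic CH S, quaternary C–CH3 R, O–CH S, spiro C R, CH–CH3 R) | CC(C)C[C@@H]1c2c(OC)c(C=O)c(OC)c(C=O)c2O[C@H]2[C@]1(C)CC[C@@]21C=C(C(C)C)CC[C@H]1C | intermediate
18 | CNP0121396.3: diformyl-dihydroxy chroman, cis-fused to a methylcyclopentane that is spiro-linked to a 3-isopropyl-6-methylcyclohex-2-ene (benzylic CH S, quaternary C–CH3 R, O–CH S, spiro C R, CH–CH3 R) | CC(C)C[C@@H]1c2c(O)c(C=O)c(O)c(C=O)c2O[C@H]2[C@]1(C)CC[C@@]21C=C(C(C)C)CC[C@H]1C | target

**Totals.** Total step count: 11. Longest linear sequence: 8 steps (steps 1, 2, 3, 4, 5, 6, 10, 11).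

**Steps most likely to fail**

Step 10 (proposed new method). It may fail through hydrogen-atom transfer to the cyclohexene, silane reduction of the formyl groups, solvolysis of the activated allylic aryl ether, or poor facial selectivity in the last hydrogen transfer. The fallback uses known reactions with isolation. It sets out from 10 and 14: the SNAr etherification is run alone (NaH, THF/DMF) and 15 is isolated. Then 15 is closed by palladium-hydride reductive enyne cyclisation (Pd2(dba)3·CHCl3, AcOH, Et3SiH, toluene), where hydropalladation of the alkyne and 6-exo carbopalladation of the cyclopentene build the quaternary centre, to give 16. Finally 16 is reduced at the styrene double bond by hydrogen-atom-transfer hydrogenation (Mn(dpm)3, PhSiH3, t-BuOOH, i-PrOH), which comes back to the route at 17. No compound outside the compound list is formed (F0).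

Step 3. It may fail through loss of chelation control, that is poor facial selectivity at the new carbinol carbon. The fallback sets the carbinol by reagent control instead. It sets out from 4: the Grignard addition is worked up without silylation to the epimeric alcohols, (2S,3R,6S)-2-(1-hydroxy-2-methylprop-2-en-1-yl)-3-methyl-6-(propan-2-yl)-2-(prop-2-en-1-yl)cyclohexan-1-one F1. Dess–Martin oxidation gives the dienone 3-methyl-2-(2-methylprop-2-enoyl)-6-(propan-2-yl)-2-(prop-2-en-1-yl)cyclohexan-1-one F2. Ring-closing metathesis (second-generation Grubbs catalyst) gives the spiro enedione 2,10-dimethyl-7-(propan-2-yl)spiro[4.5]dec-2-ene-1,6-dione F3. CBS reduction of the conjugated, less hindered carbonyl (the oxazaborolidine enantiomer that delivers hydride to the Re face, expected (R)-2-methyl-CBS, with catecholborane) gives (1S,5S,7S,10R)-1-hydroxy-2,10-dimethyl-7-(propan-2-yl)spiro[4.5]dec-2-en-6-one F4. Silylation (Et3SiOTf, 2,6-lutidine) comes back to the route at 7.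

Step 11. It may fail through Lewis-acid opening of the pyran C–O bond or hydrochlorination or migration of the ring alkene during demethylation. The fallback replaces the methyl ethers by methoxymethyl ethers before the key step. It sets out from 13: BBr3 gives 5-bromo-4-fluoro-2,6-dihydroxybenzene-1,3-dicarbaldehyde F5, and MOMCl/i-Pr2NEt gives 5-bromo-4-fluoro-2,6-bis(methoxymethoxy)benzene-1,3-dicarbaldehyde F6. Sonogashira coupling with 3-methylbut-1-yne gives 4-fluoro-2,6-bis(methoxymethoxy)-5-(3-methylbut-1-yn-1-yl)benzene-1,3-dicarbaldehyde F7. The conditions of step 10 with 10 then lead through the bis-MOM aryl ether F8 and the bis-MOM alkylidene chroman F9 to the bis-MOM ether of the target F10. HCl in MeOH at 25 °C removes both acetals and comes back to the route at 18.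

**Further compounds**

F0 | step 10 | none | none
F1 | step 3 | (2S,3R,6S)-2-(1-hydroxy-2-methylprop-2-en-1-yl)-3-methyl-6-(propan-2-yl)-2-(prop-2-en-1-yl)cyclohexan-1-one (both carbinol epimers) | C=CC[C@@]1(C(O)C(C)=C)[C@H](C)CC[C@@H](C(C)C)C1=O
F2 | step 3 | 3-methyl-2-(2-methylprop-2-enoyl)-6-(propan-2-yl)-2-(prop-2-en-1-yl)cyclohexan-1-one (allyl trans to methyl) | C=CC[C@@]1(C(=O)C(C)=C)[C@H](C)CC[C@@H](C(C)C)C1=O
F3 | step 3 | 2,10-dimethyl-7-(propan-2-yl)spiro[4.5]dec-2-ene-1,6-dione (configuration as in 7) | O=C2C(C)=CC[C@@]21C(=O)[C@H](C(C)C)CC[C@H]1C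
F4 | step 3 | (1S,5S,7S,10R)-1-hydroxy-2,10-dimethyl-7-(propan-2-yl)spiro[4.5]dec-2-en-6-one | O[C@H]2C(C)=CC[C@@]21C(=O)[C@H](C(C)C)CC[C@H]1C
F5 | step 11 | 5-bromo-4-fluoro-2,6-dihydroxybenzene-1,3-dicarbaldehyde | Oc1c(Br)c(F)c(C=O)c(O)c1C=O
F6 | step 11 | 5-bromo-4-fluoro-2,6-bis(methoxymethoxy)benzene-1,3-dicarbaldehyde | COCOc1c(Br)c(F)c(C=O)c(OCOC)c1C=O
F7 | step 11 | 4-fluoro-2,6-bis(methoxymethoxy)-5-(3-methylbut-1-yn-1-yl)benzene-1,3-dicarbaldehyde | COCOc1c(C#CC(C)C)c(F)c(C=O)c(OCOC)c1C=O
F8 | step 11 | bis-MOM analogue of aryl ether 15 | CC(C)C#Cc1c(OCOC)c(C=O)c(OCOC)c(C=O)c1O[C@H]2C(C)=CC[C@@]21C=C(C(C)C)CC[C@H]1C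
F9 | step 11 | bis-MOM analogue of alkylidene chroman 16 | CC(C)C=C1c2c(OCOC)c(C=O)c(OCOC)c(C=O)c2O[C@H]2[C@]1(C)CC[C@@]21C=C(C(C)C)CC[C@H]1C
F10 | step 11 | bis(methoxymethyl) ether of the target | CC(C)C[C@@H]1c2c(OCOC)c(C=O)c(OCOC)c(C=O)c2O[C@H]2[C@]1(C)CC[C@@]21C=C(C(C)C)CC[C@H]1C
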